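The runs come from a simulation with constants of no real substance.

Every part of the charged free monomer is free, in chains or gone elsewhere, so these fractions sum to one, and the fraction left is the one to follow.

- teal: free monomer 2.8 M; protic impurity 0.84 M; initiator 73 mM; the very flask that is asked about, followed so far
- flask: free monomer 2.8 M; protic impurity 0.840 M; initiator 73 mM; time 15 h

teal run (percent of the free monomer charged)

| time / h | monomer in chains / % | free monomer / % |
|---|---|---|
| 0.200 | 0.6 | 98.7 |
| 0.333 | 1.5 | 98.2 |
| 0.667 | 2.4 | 94.8 |
| 1.00 | 5.0 | 92.4 |
| 1.50 | 7.8 | 87.3 |
| 2.50 | 14.7 | 79.2 |

(readings scatter by 0.3 percentage points)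

- the average divides the monomer in chains by the number of chains begun, living and dead together
- the numbers in the tables scatter with a standard deviation of 0.3 percentage points
- the earlier runs do not show the number of chains; that part of a forecast is a guess

1. average number of monomer units in a chain (chains begun, living or dead) at 15 h
2. part of the free monomer that has reacted at 15 h

Between 1.50 h and 2.50 h the fraction left in the teal run fell from 87.3% to 79.2%, so its logarithm fell by 0.0974 h⁻¹. This share of the free monomer present that disappears per hour is the loss rate, a reading and a pseudo-first-order constant for as long as it stays constant.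

My own bracket for c starts from it. If the loss rate holds from 2.50 h to 15 h, c comes to 76.6%, which I take as an estimated ceiling. For a floor, chain growth is taken to stop at 2.50 h. The fraction of the teal run then neither free nor in chains, spread over the time so far, gives a side loss of 0.0244 h⁻¹, and letting that go on as a share of the free monomer present gives c = 41.6%.

The forecast gives dp 18 and c 74%, on the ground “total decay is about 0.09 h⁻¹, leaving about 26% free monomer at 15 h”; its c lies below the ceiling and above the floor.

The flask gives dp 16.9 and c 61.7%, which is 12 percentage points below the forecast and above the floor.

    free monomer → uncatalysed product (k = 0.00370 h⁻¹)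
    free monomer + initiator → living end + monomer in chains (k = 0.330 M⁻¹ h⁻¹)
    monomer in chains + living end → free monomer + living end, rate k3*[living end] as long as [monomer in chains] is above zero (k = 2.40 h⁻¹)
    free monomer + living end → monomer in chains + living end, rate k4*[living end]*[free monomer] (k = 2.30 M⁻¹ h⁻¹)
    initiator → spent initiator (k = 0.0460 h⁻¹)
    protic impurity + free monomer → quenched substrate (k = 0.0340 M⁻¹ h⁻¹)

At 15.0 h the flask makes monomer in chains 1.03 times as fast as it uses it up, each step taken net. Over the whole run the mean loss rate of the flask is 0.0640 h⁻¹, or 0.657 of the reading 0.0974 h⁻¹. A neighbour flask charged with 0.029 M of initiator keeps 50% of its free monomer at 15 h, so its mean loss rate is 0.0466 h⁻¹, half of the reading 0.0974 h⁻¹.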